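Count what each Z costs in E before anything else.

    L + E → G + X (k1 = 47 L mol⁻¹ min⁻¹)
    X + E → G + Q (k2 = 21 L mol⁻¹ min⁻¹)
    Z + E → G + L (k3 = 6.9 L mol⁻¹ min⁻¹)

Z 0.34 M (in portions, 3); E 0.340 M; time 6.0 h; the portions of Z follow each other after 4.0 min, the first at the start

- which holds at 6.0 h: what has brought the reaction to rest, or that it has not come to rest (it is still moving / all of Z has reacted / E has run out first)
- X at 6.0 h, in percent of the Z charged

- the reaction counts as stopped when no species that holds the Z changes by six tenths of a point or more over the second half of the time
- run time (flask): 6.0 h

We read the flask as a ladder of times. Reckoned at the starting cE, the half-lives are 0.0434 min for L, 0.0971 min for X and 0.295 min for Z. Z is slower than the other two, so we take the L and X steps as settled and book each Z that reacts as a Q, at a price of 3 E.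

The next rung is the 4.0 min between portions, far longer than the half-life of Z at the starting cE, so the first portion gets time to react before the second arrives. The price then gives the priced turnover, the E charged over 3 times the Z charged: 33.3%. Complete exchange needs more E than the flask holds, so E is the limiting reagent.

The top rung is the 6.0 h run, far longer than the gap. We therefore expect E to give out first, with Z left near 66.7%. Our reckoning gives no figure for X.

The forecast reads: E has run out first, with X at 3.2% of the Z charged, on the ground “Portion 3 finds almost no E”.

The simulation gives E has run out first, with X at 3.19% of the Z charged and E at 0% of its charge at 6.00 h. At 0.00746 h the half-life of X by X + E was 0.17 min, far shorter than the 4.0 min between portions, and the net turnover of Z came to 36.7% against the priced 33.3%. The neighbour flask with 0.14 M of Z, priced the same way at 81.0%, leaves Z at 15.2%, a turnover of 84.8%.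

The numbers of this flask were drawn at random within sensible limits; the rest is arithmetic.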